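**Plan** (flavanone numbering: O1, C2, C3, C4, C4a, C5–C8, C8a; ring B atoms primed)

- Retrosynthesis cuts, in order: the four phenol protecting groups; the C3–C4 bond of ring C together with C2–H (retro-hydroacylation, giving aldehyde 14); the formyl carbon at C4a; the C2=C3 methylene (from an ester carbonyl); the O1–C2 ester bond, giving ring A phenol 6 and ring B acid 9.
- Forward: ring A phenol 6 (three steps from resorcinol) and ring B acid 9 (two steps) are joined as an aryl ester, which is methylenated to an aryl 1-arylvinyl ether and ortho-formylated; ring C is closed last, then two deprotections follow.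
- Enabling feature: in ring C the C4 ketone lies between arene carbon C4a and an unsubstituted C3H2 bonded to C2, which carries O1, ring B and one hydrogen. The C3–C4 and C2–H bonds are exactly what addition of a formyl C–H across an O1–C2(=C3H2)–aryl enol ether leaves, and O1 on C8a, ortho to C4a, makes that addition a six-ring closure.
- Stereochemistry: C2 (S) is the only stereocenter; it is created in the ring closure under control of a chiral bisphosphine on rhodium, under neutral conditions. The 6-prenyl (not 8-prenyl) pattern follows from the mirror symmetry of phenol 6, whose two positions ortho to OH are equivalent.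

Key step: step 9

Assumption: 2,4-dihydroxy-5-methoxybenzaldehyde (7) is taken as a catalogue compound, and since the sense of induction in step 9 cannot be predicted with confidence for this substrate class, MeO-BIPHEP is used as the enantiomer that the first run shows to be the one leading to (2S).

Step 1
Reactants: 1 resorcinol
Product: 2 1,3-bis(methoxymethoxy)benzene
Conditions: MOMCl (2.5 equiv), K2CO3, acetone, 0 °C to rt
Reagents that add atoms: chloromethyl methyl ether, COCCl
Why: Williamson-type O-alkylation of both phenols with the hard electrophile MOMCl should give the bis-acetal, which supplies the directing groups for both later metalations.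

Step 2
Reactants: 2 1,3-bis(methoxymethoxy)benzene
Product: 4 1,3-bis(methoxymethoxy)-2-(3-methylbut-2-en-1-yl)benzene, via 2-lithio-1,3-bis(methoxymethoxy)benzene 3 (not isolated)
Conditions: n-BuLi, THF, 0 °C; then prenyl bromide, −78 °C to rt
Reagents that add atoms: prenyl bromide, CC(C)=CCBr; n-butyllithium, [Li]CCCC (lithium of intermediate 3 only)
Why: Directed ortho-metalation should occur at the C–H flanked by both OMOM groups, and the aryllithium should be alkylated at the primary carbon of prenyl bromide (SN2).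

Step 3
Reactants: 4 1,3-bis(methoxymethoxy)-2-(3-methylbut-2-en-1-yl)benzene
Product: 6 3,5-bis(methoxymethoxy)-4-(3-methylbut-2-en-1-yl)phenol, via pinacol arylboronate 5 (not isolated)
Conditions: [Ir(OMe)(cod)]2 (1.5 mol %), 4,4'-di-tert-butyl-2,2'-bipyridine (3 mol %), B2pin2, THF, 60 °C; then NaBO3·4H2O, THF/H2O, rt
Reagents that add atoms: bis(pinacolato)diboron, CC1(C)OB(OC1(C)C)B1OC(C)(C)C(C)(C)O1 (boron of intermediate 5 only); sodium perborate, [Na+].[Na+].O[B-]1(O)OO[B-](O)(O)OO1 (the phenol oxygen)
Why: Sterically governed iridium-catalysed arene C–H borylation should take place only at the one ring C–H with no ortho substituent (para to the prenyl group), the trisubstituted alkene being a poor substrate, and perborate oxidation of the C–B bond (no epoxidising oxidant) should give the mirror-symmetric phenol.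

Step 4
Reactants: 7 2,4-dihydroxy-5-methoxybenzaldehyde
Product: 8 5-methoxy-2,4-bis(triisopropylsilyloxy)benzaldehyde
Conditions: TIPSOTf (2.4 equiv), 2,6-lutidine, CH2Cl2, 0 °C to rt
Reagents that add atoms: triisopropylsilyl trifluoromethanesulfonate, CC(C)[Si](OS(=O)(=O)C(F)(F)F)(C(C)C)C(C)C
Why: Silylation with the silyl triflate should also cap the hydrogen-bonded 2-OH; TIPS ethers are chosen because they do not direct lithiation, resist butyllithium and are removed by fluoride.

Step 5
Reactants: 8 5-methoxy-2,4-bis(triisopropylsilyloxy)benzaldehyde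
Product: 9 5-methoxy-2,4-bis(triisopropylsilyloxy)benzoic acid
Conditions: NaClO2, NaH2PO4, 2-methyl-2-butene, t-BuOH/H2O, rt
Reagents that add atoms: sodium chlorite, [Na+].[O-]Cl=O
Why: Pinnick oxidation should convert the aldehyde to the acid at about pH 4, where aryl TIPS ethers are stable, with the alkene scavenging hypochlorous acid.

Step 6
Reactants: 6 3,5-bis(methoxymethoxy)-4-(3-methylbut-2-en-1-yl)phenol; 9 5-methoxy-2,4-bis(triisopropylsilyloxy)benzoic acid
Product: 10 3,5-bis(methoxymethoxy)-4-(3-methylbut-2-en-1-yl)phenyl 5-methoxy-2,4-bis(triisopropylsilyloxy)benzoate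
Conditions: EDC·HCl, DMAP (0.2 equiv), CH2Cl2, rt
Reagents that add atoms: none
Why: Steglich esterification should acylate the unhindered phenol oxygen (the later O1) under conditions that leave the MOM and TIPS ethers and the prenyl group untouched.

Step 7
Reactants: 10 the aryl benzoate
Product: 11 1-[3,5-bis(methoxymethoxy)-4-(3-methylbut-2-en-1-yl)phenoxy]-1-[5-methoxy-2,4-bis(triisopropylsilyloxy)phenyl]ethene
Conditions: Cp2TiMe2 (3 equiv), toluene, 70 °C, dark; filtration through basic alumina
Reagents that add atoms: dimethyltitanocene Cp2TiMe2, [CH3-].[CH3-].[Ti+4].c1cc[cH-]c1.c1cc[cH-]c1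
Why: Petasis methylenation (titanium methylidene, [2+2] addition and cycloreversion) should turn the only carbonyl group, the aryl ester, into the acid-sensitive aryl 1-arylvinyl ether without a Lewis acid.

Step 8
Reactants: 11 the aryl 1-arylvinyl ether
Product: 14 2,4-bis(methoxymethoxy)-3-(3-methylbut-2-en-1-yl)-6-({1-[5-methoxy-2,4-bis(triisopropylsilyloxy)phenyl]ethenyl}oxy)benzaldehyde, via ring A aryllithium 12 (not isolated), via lithium hemiaminal alkoxide 13 (not isolated)
Conditions: n-BuLi, TMEDA, THF, −78 to −30 °C; DMF, −78 °C to rt; aq. NH4Cl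
Reagents that add atoms: N,N-dimethylformamide, CN(C)C=O; n-butyllithium, [Li]CCCC (lithium of intermediates 12 and 13 only)
Why: Directed ortho-metalation should occur at one of the two equivalent ring A C–H bonds flanked by OMOM and the vinyloxy oxygen (ring B offers only a C–H shielded by two OTIPS groups and one next to the weak director OMe), and DMF formylation then places the formyl carbon ortho to O1 with the prenyl group fixed at the later C6.

Step 9
Reactants: 14 the 2-(1-arylvinyloxy)benzaldehyde
Product: 15 (2S)-5,7-bis(methoxymethoxy)-2-[5-methoxy-2,4-bis(triisopropylsilyloxy)phenyl]-6-(3-methylbut-2-en-1-yl)chroman-4-one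
Conditions: [Rh(cod)Cl]2 (2.5 mol %), MeO-BIPHEP (5.5 mol %, the enantiomer that delivers 2S), Na[B(3,5-(CF3)2C6H3)4] (6 mol %), 4 Å molecular sieves, degassed THF, 60 °C
Reagents that add atoms: none
Why: Proposed new method: oxidative addition of the formyl C–H of 14 to the cationic bisphosphine complex of monovalent rhodium should give an acyl hydride of trivalent rhodium held by the flanking ether oxygens, the enol-ether alkene then inserts into Rh–H with hydride going to the internal O- and aryl-bearing carbon (the later C2) and rhodium to the terminal CH2, and C–C reductive elimination from the seven-membered acyl alkyl rhodacycle forms the CH2–C(=O) bond (C3–C4). The closest known reaction type is the rhodium-catalysed enantioselective intramolecular hydroacylation of 1,1-disubstituted alkenes (ortho-allylbenzaldehydes, N-allyl and N-vinyl heteroaryl carboxaldehydes), which gives five- and six-membered benzo-fused ketones with a β-stereocenter; new here are an aryl 1-arylvinyl ether as the alkene and a stereocenter bearing oxygen and aryl. Ring C closes in the 6-endo-trig mode, both alkene carbons entering the ring. The C2 stereocenter is created in the hydride-insertion step and is controlled only by the chiral ligand, which selects the enantioface of the prochiral alkene. The step needs endo over exo regioselectivity (exo would require a tertiary benzylic alkylrhodium and a quaternary centre on reductive elimination), insertion faster than decarbonylation (helped by O-chelation of the acyl hydride and by the absence of allylic hydrogens, so no alkene isomerisation can compete) and chemoselectivity over the prenyl group (a remote trisubstituted alkene that should not insert). The medium is neutral, so the C2–O1 bond of the flavanone cannot open by retro-oxa-Michael reaction.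

Step 10
Reactants: 15 the protected flavanone
Product: 16 (2S)-5,7-dihydroxy-2-[5-methoxy-2,4-bis(triisopropylsilyloxy)phenyl]-6-(3-methylbut-2-en-1-yl)chroman-4-one
Conditions: 3 M aq. HCl, MeOH/THF, 40 °C
Reagents that add atoms: none
Why: Acid-catalysed acetal methanolysis should remove both MOM groups (the 5-OMOM peri to the ketone is especially labile) under conditions the prenyl group tolerates and in which no phenoxide forms, while ring B still carries silyl ethers, so C2 should keep its configuration.

Step 11
Reactants: 16 the 5,7-dihydroxy bis-silyl ether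
Product: 17 kushenol V, (2S)-2-(2,4-dihydroxy-5-methoxyphenyl)-5,7-dihydroxy-6-(3-methylbut-2-en-1-yl)chroman-4-one
Conditions: Bu4NF (2.4 equiv), AcOH (3 equiv), THF, 0 °C to rt
Reagents that add atoms: none
Why: Fluoride-induced Si–O cleavage buffered with acetic acid should free both ring B phenols while protonating the 4'-phenoxide before it can expel O1 through a quinone methide, which would racemise C2.

**Compound list**

1 | resorcinol | Oc1cccc(O)c1 | starting material
2 | 1,3-bis(methoxymethoxy)benzene | COCOc1cccc(OCOC)c1 | intermediate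
3 | 2-lithio-1,3-bis(methoxymethoxy)benzene (not isolated) | COCOc1cccc(OCOC)c1[Li] | intermediate
4 | 1,3-bis(methoxymethoxy)-2-(3-methylbut-2-en-1-yl)benzene | COCOc1cccc(OCOC)c1CC=C(C)C | intermediate
5 | 2-[3,5-bis(methoxymethoxy)-4-(3-methylbut-2-en-1-yl)phenyl]-4,4,5,5-tetramethyl-1,3,2-dioxaborolane (not isolated) | CC(C)=CCc1c(OCOC)cc(cc1OCOC)B1OC(C)(C)C(C)(C)O1 | intermediate
6 | 3,5-bis(methoxymethoxy)-4-(3-methylbut-2-en-1-yl)phenol | CC(C)=CCc1c(OCOC)cc(O)cc1OCOC | intermediate
7 | 2,4-dihydroxy-5-methoxybenzaldehyde | COc1cc(C=O)c(O)cc1O | starting material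
8 | 5-methoxy-2,4-bis(triisopropylsilyloxy)benzaldehyde | COc1cc(C=O)c(O[Si](C(C)C)(C(C)C)C(C)C)cc1O[Si](C(C)C)(C(C)C)C(C)C | intermediate
9 | 5-methoxy-2,4-bis(triisopropylsilyloxy)benzoic acid | COc1cc(C(O)=O)c(O[Si](C(C)C)(C(C)C)C(C)C)cc1O[Si](C(C)C)(C(C)C)C(C)C | intermediate
10 | 3,5-bis(methoxymethoxy)-4-(3-methylbut-2-en-1-yl)phenyl 5-methoxy-2,4-bis(triisopropylsilyloxy)benzoate | COc1cc(C(=O)Oc2cc(OCOC)c(CC=C(C)C)c(OCOC)c2)c(O[Si](C(C)C)(C(C)C)C(C)C)cc1O[Si](C(C)C)(C(C)C)C(C)C | intermediate
11 | 1-[3,5-bis(methoxymethoxy)-4-(3-methylbut-2-en-1-yl)phenoxy]-1-[5-methoxy-2,4-bis(triisopropylsilyloxy)phenyl]ethene | COc1cc(C(=C)Oc2cc(OCOC)c(CC=C(C)C)c(OCOC)c2)c(O[Si](C(C)C)(C(C)C)C(C)C)cc1O[Si](C(C)C)(C(C)C)C(C)C | intermediate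
12 | ring A 2-lithio derivative of 11 (not isolated) | COc1cc(C(=C)Oc2cc(OCOC)c(CC=C(C)C)c(OCOC)c2[Li])c(O[Si](C(C)C)(C(C)C)C(C)C)cc1O[Si](C(C)C)(C(C)C)C(C)C | intermediate
13 | lithium hemiaminal alkoxide from 12 and DMF (not isolated) | COc1cc(C(=C)Oc2cc(OCOC)c(CC=C(C)C)c(OCOC)c2C(O[Li])N(C)C)c(O[Si](C(C)C)(C(C)C)C(C)C)cc1O[Si](C(C)C)(C(C)C)C(C)C | intermediate
14 | 2,4-bis(methoxymethoxy)-3-(3-methylbut-2-en-1-yl)-6-({1-[5-methoxy-2,4-bis(triisopropylsilyloxy)phenyl]ethenyl}oxy)benzaldehyde | COc1cc(C(=C)Oc2cc(OCOC)c(CC=C(C)C)c(OCOC)c2C=O)c(O[Si](C(C)C)(C(C)C)C(C)C)cc1O[Si](C(C)C)(C(C)C)C(C)C | intermediate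
15 | (2S)-5,7-bis(methoxymethoxy)-2-[5-methoxy-2,4-bis(triisopropylsilyloxy)phenyl]-6-(3-methylbut-2-en-1-yl)chroman-4-one | COc1cc([C@@H]2CC(=O)c3c(cc(OCOC)c(CC=C(C)C)c3OCOC)O2)c(O[Si](C(C)C)(C(C)C)C(C)C)cc1O[Si](C(C)C)(C(C)C)C(C)C | intermediate
16 | (2S)-5,7-dihydroxy-2-[5-methoxy-2,4-bis(triisopropylsilyloxy)phenyl]-6-(3-methylbut-2-en-1-yl)chroman-4-one | COc1cc([C@@H]2CC(=O)c3c(cc(O)c(CC=C(C)C)c3O)O2)c(O[Si](C(C)C)(C(C)C)C(C)C)cc1O[Si](C(C)C)(C(C)C)C(C)C | intermediate
17 | kushenol V, (2S)-2-(2,4-dihydroxy-5-methoxyphenyl)-5,7-dihydroxy-6-(3-methylbut-2-en-1-yl)chroman-4-one | COc1cc([C@@H]2CC(=O)c3c(cc(O)c(CC=C(C)C)c3O)O2)c(O)cc1O | target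

**Totals**

Total step count: 11. Longest linear sequence: 9 steps (steps 1, 2, 3, 6, 7, 8, 9, 10, 11 from resorcinol); the ring B branch (steps 4, 5) joins at step 6.

**Steps most likely to fail**

1. Step 9 (proposed new method). What may go wrong: decarbonylation of the acyl rhodium hydride or exo insertion outrunning the endo hydroacylation, or weak enantioface discrimination at the alkene next to the bulky ortho-silyloxy aryl group. The fallback uses known chemistry (chalcone route with enantioselective oxa-Michael ring closure), sets out from phenol 6 and aldehyde 8 and returns at flavanone 15.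
   - Magnesium-mediated ortho-formylation of 6 (MgCl2, Et3N, paraformaldehyde, MeCN, reflux) should give 6-hydroxy-2,4-bis(methoxymethoxy)-3-(3-methylbut-2-en-1-yl)benzaldehyde F1.
   - Addition of MeMgBr (excess, THF, 0 °C) should give 1-[6-hydroxy-2,4-bis(methoxymethoxy)-3-(3-methylbut-2-en-1-yl)phenyl]ethan-1-ol F2, and MnO2 (CH2Cl2) should oxidise it to 1-[6-hydroxy-2,4-bis(methoxymethoxy)-3-(3-methylbut-2-en-1-yl)phenyl]ethan-1-one F3.
   - Claisen–Schmidt condensation of F3 with 8 (Ba(OH)2·8H2O, MeOH, rt) should give (E)-1-[6-hydroxy-2,4-bis(methoxymethoxy)-3-(3-methylbut-2-en-1-yl)phenyl]-3-[5-methoxy-2,4-bis(triisopropylsilyloxy)phenyl]prop-2-en-1-one F4.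
   - Intramolecular oxa-Michael addition of F4 under a quinine- or quinidine-derived bifunctional thiourea (toluene, rt; whichever catalyst gives the drawn configuration) should close the O1–C2 bond to give 15. Selectivity is expected to be lower than a metal-catalysed route would aim for, so enrichment by crystallisation should be planned.

2. Step 3. What may go wrong: hydroboration or allylic/vinylic borylation of the prenyl double bond by the iridium boryl species and pinacolborane competing with arene C–H borylation. The fallback introduces the phenol oxygen before the alkene; it sets out from 2 and returns at 6.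
   - The same borylation on alkene-free 2 should give 2-[3,5-bis(methoxymethoxy)phenyl]-4,4,5,5-tetramethyl-1,3,2-dioxaborolane F5, oxidised in the flask (NaBO3·4H2O) to 3,5-bis(methoxymethoxy)phenol F6.
   - TIPSCl/imidazole (DMF) should give [3,5-bis(methoxymethoxy)phenoxy]triisopropylsilane F7.
   - n-BuLi (THF, 0 °C) should metalate between the two OMOM groups to give the 4-lithio derivative of the silyl ether F8, and prenyl bromide should give [3,5-bis(methoxymethoxy)-4-(3-methylbut-2-en-1-yl)phenoxy]triisopropylsilane F9.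
   - Bu4NF (THF) should then release 6.

3. Step 8. What may go wrong: loss of regiocontrol in the lithiation (deprotonation at ring B or at the benzylic/allylic CH2) or addition of butyllithium to the styrenyl enol ether. The fallback fixes the metalation site by halogen–metal exchange; it sets out from 6 and returns at aryllithium 12.
   - ortho-Iodination of 6 (I2, morpholine, CH2Cl2, 0 °C) should give 2-iodo-3,5-bis(methoxymethoxy)-4-(3-methylbut-2-en-1-yl)phenol F10.
   - Steglich esterification with 9 should give 2-iodo-3,5-bis(methoxymethoxy)-4-(3-methylbut-2-en-1-yl)phenyl 5-methoxy-2,4-bis(triisopropylsilyloxy)benzoate F11.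
   - Petasis methylenation (Cp2TiMe2, toluene, 70 °C) should give 1-[2-iodo-3,5-bis(methoxymethoxy)-4-(3-methylbut-2-en-1-yl)phenoxy]-1-[5-methoxy-2,4-bis(triisopropylsilyloxy)phenyl]ethene F12.
   - Iodine–lithium exchange (n-BuLi, THF, −78 °C), much faster than any deprotonation, should give 12, which is formylated with DMF as in step 8.

**Further compounds**

F1 | step 9 | 6-hydroxy-2,4-bis(methoxymethoxy)-3-(3-methylbut-2-en-1-yl)benzaldehyde | O=Cc1c(O)cc(OCOC)c(CC=C(C)C)c1OCOC
F2 | step 9 | 1-[6-hydroxy-2,4-bis(methoxymethoxy)-3-(3-methylbut-2-en-1-yl)phenyl]ethan-1-ol (racemic) | CC(O)c1c(O)cc(OCOC)c(CC=C(C)C)c1OCOC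
F3 | step 9 | 1-[6-hydroxy-2,4-bis(methoxymethoxy)-3-(3-methylbut-2-en-1-yl)phenyl]ethan-1-one | CC(=O)c1c(O)cc(OCOC)c(CC=C(C)C)c1OCOC
F4 | step 9 | (E)-1-[6-hydroxy-2,4-bis(methoxymethoxy)-3-(3-methylbut-2-en-1-yl)phenyl]-3-[5-methoxy-2,4-bis(triisopropylsilyloxy)phenyl]prop-2-en-1-one | COc1cc(/C=C/C(=O)c2c(O)cc(OCOC)c(CC=C(C)C)c2OCOC)c(O[Si](C(C)C)(C(C)C)C(C)C)cc1O[Si](C(C)C)(C(C)C)C(C)C
F5 | step 3 | 2-[3,5-bis(methoxymethoxy)phenyl]-4,4,5,5-tetramethyl-1,3,2-dioxaborolane | COCOc1cc(OCOC)cc(c1)B1OC(C)(C)C(C)(C)O1
F6 | step 3 | 3,5-bis(methoxymethoxy)phenol | COCOc1cc(O)cc(OCOC)c1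
F7 | step 3 | [3,5-bis(methoxymethoxy)phenoxy]triisopropylsilane | COCOc1cc(O[Si](C(C)C)(C(C)C)C(C)C)cc(OCOC)c1
F8 | step 3 | [4-lithio-3,5-bis(methoxymethoxy)phenoxy]triisopropylsilane | COCOc1cc(O[Si](C(C)C)(C(C)C)C(C)C)cc(OCOC)c1[Li]
F9 | step 3 | [3,5-bis(methoxymethoxy)-4-(3-methylbut-2-en-1-yl)phenoxy]triisopropylsilane | COCOc1cc(O[Si](C(C)C)(C(C)C)C(C)C)cc(OCOC)c1CC=C(C)C
F10 | step 8 | 2-iodo-3,5-bis(methoxymethoxy)-4-(3-methylbut-2-en-1-yl)phenol | Oc1cc(OCOC)c(CC=C(C)C)c(OCOC)c1I
F11 | step 8 | 2-iodo-3,5-bis(methoxymethoxy)-4-(3-methylbut-2-en-1-yl)phenyl 5-methoxy-2,4-bis(triisopropylsilyloxy)benzoate | COc1cc(C(=O)Oc2cc(OCOC)c(CC=C(C)C)c(OCOC)c2I)c(O[Si](C(C)C)(C(C)C)C(C)C)cc1O[Si](C(C)C)(C(C)C)C(C)C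
F12 | step 8 | 1-[2-iodo-3,5-bis(methoxymethoxy)-4-(3-methylbut-2-en-1-yl)phenoxy]-1-[5-methoxy-2,4-bis(triisopropylsilyloxy)phenyl]ethene | COc1cc(C(=C)Oc2cc(OCOC)c(CC=C(C)C)c(OCOC)c2I)c(O[Si](C(C)C)(C(C)C)C(C)C)cc1O[Si](C(C)C)(C(C)C)C(C)C
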